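The cyclopentenone ring is read as a desymmetrised 2-alkylidenecyclopent-4-ene-1,3-dione: C9 and C12, the two oxygenated ring carbons flanking C8 and the C10=C11 olefin, trade oxidation levels in the precursor. There C12 is the ketone of a cross-conjugated dienone that already carries the C1–C7 chain, and C9 is a silyloxy stereocentre. The key step adds a (Z)-oct-2-enylcerium reagent through its unsubstituted terminus to the C12 carbonyl, anti to the C9 silyloxy group, forming the C12–C13 bond and the C12 stereocentre in one operation. Since the C7=C8 olefin was set E against the C12 carbonyl, later oxidation of C9 presents it as 7Z.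

Key step: step 5

Remark: prostanoid numbering is used (C1 ester carbon; ring C8–C12; octenyl chain C13–C20); the target is read as 5E,7Z,14Z,12R, i.e. C6 lies cis to the C9 carbonyl, and the four starting materials are taken as commercial.

Step 1
Reactants: 1 methyl hex-5-enoate; 2 (E)-but-2-enal
Product: 3 methyl (5E)-7-oxohept-5-enoate
Conditions: second-generation Grubbs catalyst (cat.), excess 2, CH2Cl2, 40 °C
Reagents that add atoms: none
Why: Olefin cross-metathesis of a terminal olefin with an electron-poor enal partner should favour the cross product as the E-enal, with propene lost.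

Step 2
Reactants: 4 (4R)-4-(tert-butyldimethylsilyloxy)cyclopent-2-en-1-one; 3 methyl (5E)-7-oxohept-5-enoate
Product: 6 methyl (5E)-7-[(1R,5S)-5-(tert-butyldimethylsilyloxy)-2-oxocyclopent-3-en-1-yl]-7-hydroxyhept-5-enoate (side chain trans to the silyloxy group; both C7 epimers), via lithium dienolate 5 (not isolated)
Conditions: LiN(iPr)2, THF, −78 °C; then 3; AcOH, −78 °C
Reagents that add atoms: none
Why: Kinetic α′-deprotonation gives the cross-conjugated lithium dienolate, which should undergo a directed aldol addition to the aldehyde carbonyl anti to the silyloxy group; the low temperature suppresses β-elimination of silyloxide and the C7 epimers converge in step 3.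

Step 3
Reactants: 6 aldol adduct (both C7 epimers)
Product: 8 methyl (5E,7E)-7-[(5S)-5-(tert-butyldimethylsilyloxy)-2-oxocyclopent-3-en-1-ylidene]hept-5-enoate (C6 on the side of the silyloxy carbon), via allylic mesylate 7 (not isolated)
Conditions: MsCl, Et3N, CH2Cl2, −20 °C to 20 °C
Reagents that add atoms: none
Why: Mesylation followed by E1cB elimination through the ketone enolate should give the thermodynamically preferred E-alkylidene ketone, with C6 turned away from the C12 carbonyl oxygen and towards C9.

Step 4
Reactants: 9 oct-1-ene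
Product: 11 tributyl[(2Z)-oct-2-en-1-yl]stannane, via (Z)-oct-2-enylpotassium 10 (not isolated)
Conditions: nBuLi, KOtBu, hexane, 20 °C; THF, −50 °C; Bu3SnCl, −78 °C; H2O
Reagents that add atoms: tributyltin chloride, CCCC[Sn](Cl)(CCCC)CCCC
Why: Superbase allylic metalation gives the 2-alkenylpotassium, which equilibrates to the endo (Z) form whatever geometry forms first, and stannylation should occur at the unsubstituted terminus with retention, as in the standard preparation of (Z)-crotylstannanes.

Step 5
Reactants: 8 methyl (5E,7E)-7-[(5S)-5-(tert-butyldimethylsilyloxy)-2-oxocyclopent-3-en-1-ylidene]hept-5-enoate; 11 tributyl[(2Z)-oct-2-en-1-yl]stannane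
Product: 14 methyl (5E,7E)-7-[(2R,5S)-5-(tert-butyldimethylsilyloxy)-2-hydroxy-2-[(2Z)-oct-2-en-1-yl]cyclopent-3-en-1-ylidene]hept-5-enoate (hydroxyl cis to the silyloxy group), via (Z)-oct-2-enyllithium 12 (not isolated), via (Z)-oct-2-enylcerium dichloride 13 (not isolated)
Conditions: MeLi, THF, −78 °C; CeCl3, −78 °C; then 8, −78 °C; H2O
Reagents that add atoms: none
Why: Tin–lithium exchange gives the (Z)-allyllithium, which is transmetalated at −78 °C to the oxophilic, weakly basic allylcerium dichloride; this should add 1,2 to the C12 carbonyl rather than 1,4 or 1,6 to the dienone, to the ester, or as a base at the acidic C9–H. The closest known reaction type is the 1,2-addition of allylcerium reagents to enals and enones through the less substituted allyl terminus with retention of Z geometry at low temperature. No ring is closed. The new C12 stereocentre is controlled by the C9 stereocentre: the bulky silyloxy group shields one face of the flat dienone, so the allyl group should enter anti to it and the hydroxyl end up cis (12R). The step needs α- over γ-regioselectivity, secured by the cerium counter-ion and by the congestion of a γ-attack (a branched carbon on a fully substituted carbinol carbon), and Z retention, secured by keeping lithium and cerium species at −78 °C.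

Step 6
Reactants: 14 silyl ether carbinol
Product: 15 methyl (5E,7E)-7-[(2R,5S)-2,5-dihydroxy-2-[(2Z)-oct-2-en-1-yl]cyclopent-3-en-1-ylidene]hept-5-enoate (cis-diol)
Conditions: Bu4NF, AcOH, THF, 0 °C to 20 °C
Reagents that add atoms: none
Why: Fluoride-mediated desilylation buffered with acetic acid should free the C9 alcohol without ionising the doubly allylic alcohols.

Step 7
Reactants: 15 cis-diol
Product: 16 methyl (5E,7Z,12R,14Z)-12-hydroxy-9-oxoprosta-5,7,10,14-tetraen-1-oate
Conditions: MnO2, CH2Cl2, 20 °C
Reagents that add atoms: none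
Why: MnO2 allylic oxidation should take only the doubly allylic secondary alcohol, erasing the C9 relay stereocentre; the untouched C7=C8 olefin is now Z with respect to the new C9 carbonyl (the descriptor changes, the geometry does not).

Step 8
Reactants: 16 hydroxy dienone
Product: 17 methyl (5E,7Z,14Z)-10,11-epoxy-12-hydroxy-9-oxoprosta-5,7,14-trien-1-oate (epoxide cis to the 12-hydroxyl; C12 as in 16)
Conditions: tBuOOH (in decane), DBU, CH2Cl2, 0 °C
Reagents that add atoms: tert-butyl hydroperoxide, CC(C)(C)OO
Why: Weitz–Scheffer nucleophilic epoxidation should attack the less substituted endocyclic enone β-carbon C11 and leave the isolated Z-olefin alone; the epoxide configuration is of no consequence.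

Step 9
Reactants: 17 epoxy ketone
Product: 19 methyl (5E,7Z,12R,14Z)-10-chloro-12-hydroxy-9-oxoprosta-5,7,10,14-tetraen-1-oate, via chlorohydrin 18 (not isolated)
Conditions: HCl (4 M in 1,4-dioxane), CH2Cl2, −20 to 0 °C
Reagents that add atoms: hydrogen chloride, Cl
Why: Chloride should open the protonated epoxy ketone by SN2 at C10, the carbon α to the carbonyl (C11 is neopentyl-like), and the β-hydroxy-α-chloro ketone should dehydrate to the 2-chloroenone, the classical epoxy ketone to α-chloroenone conversion.

Step 10
Reactants: 19 chloro hydroxy dienone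
Product: 20 methyl (5E,7Z,12R,14Z)-12-acetoxy-10-chloro-9-oxoprosta-5,7,10,14-tetraen-1-oate (target)
Conditions: Ac2O, DMAP (cat.), pyridine, CH2Cl2, 0 °C to 20 °C
Reagents that add atoms: acetic anhydride, CC(=O)OC(C)=O
Why: DMAP-catalysed acyl transfer (Steglich-type acylation) should esterify the hindered tertiary alcohol, whose ionisation is disfavoured by the adjacent dienone.

Compound list
1 | methyl hex-5-enoate | C=CCCCC(=O)OC | starting material
2 | (E)-but-2-enal | C/C=C/C=O | starting material
3 | methyl (5E)-7-oxohept-5-enoate | O=C/C=C/CCCC(=O)OC | intermediate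
4 | (4R)-4-(tert-butyldimethylsilyloxy)cyclopent-2-en-1-one | O=C1C=C[C@H](O[Si](C)(C)C(C)(C)C)C1 | starting material
5 | lithium α′-dienolate of 4 (C5 deprotonated; silyloxy centre unchanged) | [Li]OC1=C[C@@H](O[Si](C)(C)C(C)(C)C)C=C1 | intermediate
6 | methyl (5E)-7-[(1R,5S)-5-(tert-butyldimethylsilyloxy)-2-oxocyclopent-3-en-1-yl]-7-hydroxyhept-5-enoate (side chain trans to silyloxy; C7 epimers) | O=C1C=C[C@H](O[Si](C)(C)C(C)(C)C)[C@H]1C(O)/C=C/CCCC(=O)OC | intermediate
7 | C7 methanesulfonate of 6 | O=C1C=C[C@H](O[Si](C)(C)C(C)(C)C)[C@H]1C(OS(C)(=O)=O)/C=C/CCCC(=O)OC | intermediate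
8 | methyl (5E,7E)-7-[(5S)-5-(tert-butyldimethylsilyloxy)-2-oxocyclopent-3-en-1-ylidene]hept-5-enoate | O=C1C=C[C@H](O[Si](C)(C)C(C)(C)C)/C1=C\C=C\CCCC(=O)OC | intermediate
9 | oct-1-ene | C=CCCCCCC | starting material
10 | (Z)-oct-2-en-1-ylpotassium | CCCCC/C=C\C[K] | intermediate
11 | tributyl[(2Z)-oct-2-en-1-yl]stannane | CCCCC/C=C\C[Sn](CCCC)(CCCC)CCCC | intermediate
12 | (Z)-oct-2-en-1-yllithium | CCCCC/C=C\C[Li] | intermediate
13 | dichloro[(2Z)-oct-2-en-1-yl]cerium | CCCCC/C=C\C[Ce](Cl)Cl | intermediate
14 | methyl (5E,7E)-7-[(2R,5S)-5-(tert-butyldimethylsilyloxy)-2-hydroxy-2-[(2Z)-oct-2-en-1-yl]cyclopent-3-en-1-ylidene]hept-5-enoate | CCCCC/C=C\C[C@@]1(O)C=C[C@H](O[Si](C)(C)C(C)(C)C)/C1=C\C=C\CCCC(=O)OC | intermediate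
15 | methyl (5E,7E)-7-[(2R,5S)-2,5-dihydroxy-2-[(2Z)-oct-2-en-1-yl]cyclopent-3-en-1-ylidene]hept-5-enoate | CCCCC/C=C\C[C@@]1(O)C=C[C@H](O)/C1=C\C=C\CCCC(=O)OC | intermediate
16 | methyl (5E,7Z,12R,14Z)-12-hydroxy-9-oxoprosta-5,7,10,14-tetraen-1-oate | CCCCC/C=C\C[C@@]1(O)C=CC(=O)/C1=C\C=C\CCCC(=O)OC | intermediate
17 | methyl (5E,7Z,14Z)-10,11-epoxy-12-hydroxy-9-oxoprosta-5,7,14-trien-1-oate (epoxide cis to 12-OH) | CCCCC/C=C\C[C@@]1(O)[C@@H]2O[C@@H]2C(=O)/C1=C\C=C\CCCC(=O)OC | intermediate
18 | methyl (5E,7Z,14Z)-10-chloro-11,12-dihydroxy-9-oxoprosta-5,7,14-trien-1-oate (Cl trans to 11-OH; 11-OH cis to 12-OH) | CCCCC/C=C\C[C@@]1(O)[C@H](O)[C@@H](Cl)C(=O)/C1=C\C=C\CCCC(=O)OC | intermediate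
19 | methyl (5E,7Z,12R,14Z)-10-chloro-12-hydroxy-9-oxoprosta-5,7,10,14-tetraen-1-oate | CCCCC/C=C\C[C@@]1(O)C=C(Cl)C(=O)/C1=C\C=C\CCCC(=O)OC | intermediate
20 | methyl (5E,7Z,12R,14Z)-12-acetoxy-10-chloro-9-oxoprosta-5,7,10,14-tetraen-1-oate | CCCCC/C=C\C[C@@]1(OC(C)=O)C=C(Cl)C(=O)/C1=C\C=C\CCCC(=O)OC | target

Total step count: 10. Longest linear sequence: 9 steps (steps 1, 2, 3, 5, 6, 7, 8, 9, 10).

Steps most likely to fail

Step 5. The allylmetal may bond through its substituted (γ) terminus, may stereomutate to the E form during transmetalation, or may add in conjugate fashion to the dienone. The fallback sets out from 8 and removes every regio- and stereochemical question from the nucleophile. The symmetrical allyl reagent prepared from allylmagnesium bromide (CH2=CHCH2MgBr) and CeCl3 should add to C12 under the same anti facial control. This gives methyl (5E,7E)-7-[(2R,5S)-5-(tert-butyldimethylsilyloxy)-2-hydroxy-2-(prop-2-en-1-yl)cyclopent-3-en-1-ylidene]hept-5-enoate F1. Z-selective cross-metathesis of its terminal olefin with hept-1-ene, under the cyclometalated ruthenium catalyst Ru(NO3)(=CH-C6H4-2-OiPr)(C,C-chelating N-adamantyl-N′-(2,6-diisopropylphenyl)imidazolinylidene), should then build the C14=C15 Z-olefin. The fallback comes back to the route at 14.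

Step 9. Acid and chloride may equilibrate the 7Z olefin by reversible conjugate addition to the protonated dienone, and chloride may open the epoxide at the wrong carbon. The fallback sets out from 15 and installs chlorine before the dienone exists. Hydroxyl-directed epoxidation of the ring olefin with VO(acac)2 and tBuOOH, syn to both hydroxyls, should give the epoxy diol methyl (5E,7E)-7-[2,5-dihydroxy-3,4-epoxy-2-[(2Z)-oct-2-en-1-yl]cyclopentylidene]hept-5-enoate F2. Opening with LiCl and AcOH in THF at the less hindered C10 should give the chloro triol F3. MnO2 oxidation of its allylic C9 alcohol should give 18, this time isolated. Mesylation of the secondary C11 hydroxyl of 18 gives the mesylate F4, and E1cB loss of methanesulfonate with Et3N closes the sequence. The fallback comes back to the route at 19.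

Step 2. The lithium dienolate may lose silyloxide by β-elimination towards a cyclopentadienone, or the aldolate may revert. The fallback sets out from 4 and replaces the lithium enolate by a neutral nucleophile. Soft enolisation with Me3SiOTf and Et3N should give the trimethylsilyl dienol ether of 4 F5. A Mukaiyama aldol addition of F5 to 3, promoted by BF3·OEt2 at −78 °C, comes back to the route at 6.

Further compounds
F1 | step 5 | methyl (5E,7E)-7-[(2R,5S)-5-(tert-butyldimethylsilyloxy)-2-hydroxy-2-(prop-2-en-1-yl)cyclopent-3-en-1-ylidene]hept-5-enoate | C=CC[C@@]1(O)C=C[C@H](O[Si](C)(C)C(C)(C)C)/C1=C\C=C\CCCC(=O)OC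
F2 | step 9 | methyl (5E,7E)-7-[2,5-dihydroxy-3,4-epoxy-2-[(2Z)-oct-2-en-1-yl]cyclopentylidene]hept-5-enoate (epoxide cis to both hydroxyls; C9 and C12 as in 15) | CCCCC/C=C\C[C@@]1(O)[C@@H]2O[C@@H]2[C@H](O)/C1=C\C=C\CCCC(=O)OC
F3 | step 9 | methyl (5E,7E)-7-[4-chloro-2,3,5-trihydroxy-2-[(2Z)-oct-2-en-1-yl]cyclopentylidene]hept-5-enoate (Cl at C10 trans to the three cis hydroxyls) | CCCCC/C=C\C[C@@]1(O)[C@H](O)[C@@H](Cl)[C@H](O)/C1=C\C=C\CCCC(=O)OC
F4 | step 9 | C11 methanesulfonate of 18 | CCCCC/C=C\C[C@@]1(O)[C@H](OS(C)(=O)=O)[C@@H](Cl)C(=O)/C1=C\C=C\CCCC(=O)OC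
F5 | step 2 | trimethylsilyl dienol ether of 4 (O-silylated α′-dienolate; silyloxy centre unchanged) | C[Si](C)(C)OC1=C[C@@H](O[Si](C)(C)C(C)(C)C)C=C1
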